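The earlier runs and the new flask stem from a simulated flask with constants of no real substance; the scatter is artificial.

At early times the flask spends left-handed substrate and spares its mirror image: at 8.00 min the left-handed substrate reads 34.6% and the right-handed substrate 50.0%. The decision for this flask is whether to add solid reagent or to leave the charge as it is, and it hangs on what the wanted excess costs in partner.

| flask | left-handed substrate | right-handed substrate | solid reagent | catalyst | remark | time |
|---|---|---|---|---|---|---|
| beta | 0.050 M | 0.050 M | 1.2 equiv | 15 mol% | the very flask that is asked about, followed so far |  |
| flask | 0.050 M | 0.050 M | 1.20 equiv | 15 mol% |  | 80 min |

beta run (percent of the left-handed substrate and right-handed substrate together charged)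

| time / min | right-handed substrate / % | left-handed substrate / % | left-handed product / % |
|---|---|---|---|
| 3.00 | 50.1 | 45.8 | 4.9 |
| 8.00 | 50.0 | 34.6 | 15.2 |
| 15.0 | 49.7 | 21.6 | 28.7 |
| 25.0 | 48.5 | 7.1 | 43.3 |
| 30.0 | 48.2 | 2.6 | 46.8 |

(scatter of a reading: 0.5 percentage points)

- catalyst is single-handed; left-handed substrate and right-handed substrate are mirror images of each other, charged as a racemate, each of them at the stated concentration
- solid reagent is a solid; its amount is given per volume of the solution
- candidate steps: partner + catalyst + left-handed substrate -> catalyst + left-handed product; partner + catalyst + right-handed substrate -> catalyst + right-handed product; solid reagent <-> partner; 2 partner -> self-condensation product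
- at the start none of the solid reagent is in solution

- whether the excess of right-handed substrate over left-handed substrate among what is left of the two reaches 98% by 80 min (no / yes)
- the highest excess of right-handed substrate over left-handed substrate among what is left of the two up to 80 min

My own reckoning joins two ends. The reading at 30.0 min gives the selectivity factor, the log of charged over left for the left-handed substrate divided by the same log for the right-handed substrate:

s = 80.6

This is a loose reading, since the right-handed loss is 1.8 percentage points against a scatter of 0.5 points. At the other end, the wanted excess means a ratio of left-handed to right-handed substrate of 0.0101. Joining the two, the right-handed substrate then keeps this fraction of its charge: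

f = 94.4%

Both substrates together have then lost, per left-handed charge:

bill = 1.05 equivalents

The partner reserve, charged solid reagent minus this bill, is:

reserve = 0.153 equivalents

At half that factor the bill is 1.10 equivalents, still less than the 1.20 charged. The last two readings give a time constant of 4.98 min, itself a scattered reading; held constant, it puts the target an estimated 8.44 min past the last reading, less than the time remaining. My decision is to add nothing.

The forecast says yes, with a top of 99.7% (range 97.5% to 100%), judging that “1.2 equiv probably leaves enough”.

    partner + catalyst + left-handed substrate → catalyst + left-handed product (k = 31.4 /M²/s)
    partner + catalyst + right-handed substrate → catalyst + right-handed product (k = 0.277 /M²/s)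
    solid reagent ⇌ partner, rate k3*(cs3 - [partner]) while solid is left; crystals form when [partner] > cs3 (solubility = 29.0 mM, k = 0.00156 /s)
    2 partner → self-condensation product (k = 0.00374 /M/s)

The flask gives yes, with a top of 99.9%, and the wanted excess stands at 45.1 min, which is 15.1 min past the last reading, later than the time-constant estimate. At 40.0 min the solid reagent is at 0% of its charge while the excess is 96.6%, so the last stretch runs on partner already in solution. The reserve, reckoned for the wanted excess and put in concentration, is 0.00767 M, and the partner in solution at 40.0 min stands at 0.00797 M, more than the reserve.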